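**Retrosynthetic overview**

- The chain is labelled C1 (on ring A, the styryl-side guaiacol ring) to C7 (on ring B, the ring of the saturated arm). The strategy rests on the C1=C2 alkene being conjugated to the C3 enol/carbonyl: C1 is the unsubstituted β-terminus of an acryloyl unit, so the ring A–C1 bond can be made by a Heck arylation.
- Last disconnection: the O–Si bond of a silyl ether on the ring B phenol, kept through the coupling and removed at the end.
- Key disconnection: ring A–C1, by Mizoroki–Heck coupling of 4-iodo-2-methoxyphenol with the ring-B-silylated 7-arylhept-1-ene-3,5-dione.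
- The vinyl diketone comes from oxidation of a C3 carbinol, itself from a C3–C4 aldol bond between acrolein and the kinetic methyl enolate of O-silyl zingerone, which supplies ring B, C4–C7 and the saturated arm.
- No ring is formed in the route; both benzene rings are bought.

Key step: step 4

Remark: the 1,3-diketones are written as the chelated C3 enol of the target SMILES; this tautomer equilibrates rapidly with the C5 enol and the diketo form, so no step is needed to set it. Names use the C1–C7 labels above as locants.

**Route**

Step 1
Reactants: 1 zingerone (4-(4-hydroxy-3-methoxyphenyl)butan-2-one)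
Product: 2 O-TBS-zingerone (4-[4-(tert-butyldimethylsilyloxy)-3-methoxyphenyl]butan-2-one)
Conditions: TBSCl, imidazole, DMF, rt
Reagents that add atoms: tert-butyldimethylsilyl chloride, CC(C)(C)[Si](C)(C)Cl
Why: Imidazole-promoted silylation of the only acidic OH (phenol protection) leaves the ketone untouched and masks the phenol against the amide base of step 2 and the hypervalent iodine oxidant of step 3.

Step 2
Reactants: 2 O-TBS-zingerone; 3 acrolein (prop-2-enal)
Product: 6 7-[4-(tert-butyldimethylsilyloxy)-3-methoxyphenyl]-3-hydroxyhept-1-en-5-one (racemic), via lithium enolate 4 (not isolated), via lithium aldolate 5 (not isolated)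
Conditions: LiN(iPr)2, THF, −78 °C; then 3, −78 °C; AcOH quench at −78 °C
Reagents that add atoms: none
Why: Kinetic deprotonation by the hindered amide at −78 °C should take a methyl hydrogen (the future C4) in preference to the C6 methylene, and the lithium enolate should undergo directed aldol 1,2-addition to the aldehyde carbon of acrolein, forming the C3–C4 bond with the vinyl group intact; the new C3 carbinol stereocenter is formed as a racemate and is erased by the oxidation in step 3.

Step 3
Reactants: 6 7-[4-(tert-butyldimethylsilyloxy)-3-methoxyphenyl]-3-hydroxyhept-1-en-5-one (racemic)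
Product: 7 (3Z)-7-[4-(tert-butyldimethylsilyloxy)-3-methoxyphenyl]-3-hydroxyhepta-1,3-dien-5-one (chelated enol of the hept-1-ene-3,5-dione)
Conditions: Dess–Martin periodinane, CH2Cl2, 0 °C
Reagents that add atoms: none
Why: Dess–Martin oxidation of a secondary allylic β-hydroxy ketone to the β-diketone runs at 0 °C under conditions that should spare the aryl silyl ether, the electron-rich ring and the terminal alkene, and the product, stabilised as its hydrogen-bonded enol, is carried straight into step 4 to limit oligomerisation.

Step 4
Reactants: 7 (3Z)-7-[4-(tert-butyldimethylsilyloxy)-3-methoxyphenyl]-3-hydroxyhepta-1,3-dien-5-one; 8 4-iodo-2-methoxyphenol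
Product: 9 (1E,3Z)-7-[4-(tert-butyldimethylsilyloxy)-3-methoxyphenyl]-3-hydroxy-1-(4-hydroxy-3-methoxyphenyl)hepta-1,3-dien-5-one
Conditions: Pd(OAc)2 (5 mol %), Bu4NCl, NaHCO3, DMF, 45 °C, 7 added over 2 h; then aq. citric acid
Reagents that add atoms: none
Why: Zerovalent palladium formed in situ from Pd(OAc)2 should insert into the C–I bond of 8, the arylpalladium iodide should add syn across the vinyl group of 7 with the aryl group going to unsubstituted C1 and palladium to C2, and syn β-hydride elimination of a C1 hydrogen should release the alkene while NaHCO3 takes up HI and returns zerovalent palladium. The closest known reaction type is the Mizoroki–Heck arylation of alkyl vinyl ketones and acrylates with aryl iodides, free iodophenols included, under ligand-free phase-transfer (Jeffery) conditions. No ring is closed and no stereocenter is created; the only stereochemical element is the C1=C2 geometry, expected to be E because elimination passes through the rotamer that keeps ring A and the C3 acyl group apart. The step needs arylation at C1 and not at C4 or on oxygen of the diketone: C1 is the sterically open, electronically favoured β-carbon of the acyl-substituted alkene, whereas α-arylation of a 1,3-diketone calls for bulky phosphine ligands and a stronger base, both absent here. The weak base, the moderate temperature and the slow addition of 7 keep the concentration of free vinyl diketonate low, which should limit its oligomerisation and 6-endo oxa-Michael closure, and the phenol of 8 stays largely un-ionised under bicarbonate. The mildly acidic work-up should release the product from its sodium or palladium diketonate as the chelated enol.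

Step 5
Reactants: 9 (1E,3Z)-7-[4-(tert-butyldimethylsilyloxy)-3-methoxyphenyl]-3-hydroxy-1-(4-hydroxy-3-methoxyphenyl)hepta-1,3-dien-5-one
Product: 10 (1E,3Z)-3-hydroxy-1,7-bis(4-hydroxy-3-methoxyphenyl)hepta-1,3-dien-5-one (target, CID5372374)
Conditions: Bu4NF, AcOH, THF, 0 °C
Reagents that add atoms: none
Why: Fluoride-induced cleavage of the aryl silyl ether (desilylation) is driven by the strong Si–F bond, and the acetic acid buffer keeps the medium non-basic so that the enolised diketone and the styryl enone should not suffer retro-Claisen cleavage or conjugate addition.

**Compound list**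

1 | zingerone, 4-(4-hydroxy-3-methoxyphenyl)butan-2-one | COc1cc(CCC(C)=O)ccc1O | starting material
2 | O-TBS-zingerone, 4-[4-(tert-butyldimethylsilyloxy)-3-methoxyphenyl]butan-2-one | COc1cc(CCC(C)=O)ccc1O[Si](C)(C)C(C)(C)C | intermediate
3 | acrolein, prop-2-enal | C=CC=O | starting material
4 | lithium enolate of 2 at the methyl carbon (lithium 4-aryl-but-1-en-2-olate) | [Li]OC(=C)CCc1ccc(O[Si](C)(C)C(C)(C)C)c(OC)c1 | intermediate
5 | lithium aldolate, lithium alkoxide of 6 (racemic) | [Li]OC(C=C)CC(=O)CCc1ccc(O[Si](C)(C)C(C)(C)C)c(OC)c1 | intermediate
6 | 7-[4-(tert-butyldimethylsilyloxy)-3-methoxyphenyl]-3-hydroxyhept-1-en-5-one (racemic) | C=CC(O)CC(=O)CCc1ccc(O[Si](C)(C)C(C)(C)C)c(OC)c1 | intermediate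
7 | (3Z)-7-[4-(tert-butyldimethylsilyloxy)-3-methoxyphenyl]-3-hydroxyhepta-1,3-dien-5-one (enol of the hept-1-ene-3,5-dione) | C=C/C(O)=C/C(=O)CCc1ccc(O[Si](C)(C)C(C)(C)C)c(OC)c1 | intermediate
8 | 4-iodo-2-methoxyphenol | COc1cc(I)ccc1O | starting material
9 | (1E,3Z)-7-[4-(tert-butyldimethylsilyloxy)-3-methoxyphenyl]-3-hydroxy-1-(4-hydroxy-3-methoxyphenyl)hepta-1,3-dien-5-one | COc1cc(/C=C/C(O)=C/C(=O)CCc2ccc(O[Si](C)(C)C(C)(C)C)c(OC)c2)ccc1O | intermediate
10 | (1E,3Z)-3-hydroxy-1,7-bis(4-hydroxy-3-methoxyphenyl)hepta-1,3-dien-5-one | COc1cc(/C=C/C(O)=C/C(=O)CCc2ccc(O)c(OC)c2)ccc1O | target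

**Step count and risks**

Total step count: 5. Longest linear sequence: 5 steps (1 → 2 → 6 → 7 → 9 → 10).

Steps most likely to fail:

1. Step 4 (Heck coupling). The vinyl diketone may be consumed by base-promoted oligomerisation or intramolecular oxa-Michael ring closure faster than carbopalladation, palladium may be sequestered by diketonate chelation, or the phenoxide of the iodide may add in conjugate fashion. The fallback sets out from 2 and avoids the vinyl diketone altogether. The kinetic enolate 4 (two equivalents, LiN(iPr)2, THF, −78 °C) is C-acetylated with 1-acetylbenzotriazole to give 6-[4-(tert-butyldimethylsilyloxy)-3-methoxyphenyl]hexane-2,4-dione F1. F1 is then condensed at its methyl terminus with vanillin under boron-mediated aldol condensation conditions (B2O3, B(OBu)3, n-BuNH2, EtOAc, 70 °C; then warm dilute aqueous acid). Boron chelation of the diketone blocks C4, and dehydration should form the C1=C2 bond as the E alkene. The route is rejoined at 9 and step 5 follows; any material already desilylated is 10.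

2. Step 3 (oxidation). Over-oxidation at C4 towards a vicinal tricarbonyl, or loss of the vinyl diketone by oligomerisation during oxidation and isolation, may occur. The fallback sets out from 2: enolate 4 (two equivalents, THF, −78 °C, AcOH quench) is acylated with 3-chloropropanoyl chloride to give 1-chloro-7-[4-(tert-butyldimethylsilyloxy)-3-methoxyphenyl]heptane-3,5-dione F2, a storable masked form of the vinyl group. F2 is dehydrochlorinated with Et3N in CH2Cl2 at 0 °C immediately before the coupling, by analogy with the elimination of β-chloro ketones to vinyl ketones. The route is rejoined at 7.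

3. Step 2 (aldol addition). Proton transfer may scramble the enolate towards the C6 side, acrolein may suffer conjugate addition or base-initiated polymerisation, and the aldolate may revert on work-up. The fallback sets out from 2: enolate 4 is trapped with TMSCl to give tert-butyl{2-methoxy-4-[3-(trimethylsilyloxy)but-3-en-1-yl]phenoxy}dimethylsilane F3, isolated free of amide base. F3 then undergoes a Mukaiyama aldol addition to acrolein (BF3·OEt2, CH2Cl2, −78 °C, aqueous work-up), which should give 1,2-addition under non-basic conditions. The route is rejoined at 6.

**Further compounds**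

F1 | step 4 | 6-[4-(tert-butyldimethylsilyloxy)-3-methoxyphenyl]hexane-2,4-dione | CC(=O)CC(=O)CCc1ccc(O[Si](C)(C)C(C)(C)C)c(OC)c1
F2 | step 3 | 1-chloro-7-[4-(tert-butyldimethylsilyloxy)-3-methoxyphenyl]heptane-3,5-dione | ClCCC(=O)CC(=O)CCc1ccc(O[Si](C)(C)C(C)(C)C)c(OC)c1
F3 | step 2 | tert-butyl{2-methoxy-4-[3-(trimethylsilyloxy)but-3-en-1-yl]phenoxy}dimethylsilane | C=C(O[Si](C)(C)C)CCc1ccc(O[Si](C)(C)C(C)(C)C)c(OC)c1
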